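The 35-membered ring of the target holds a single functional group, the lactone O1–C2(=O); the arc C3–C35 is an unbranched polymethylene chain without stereocentres. This allows the ring to be closed by ring-closing olefin metathesis at C27–C28, seven methylenes from the ring oxygen. A temporary C=C bond there costs nothing, because hydrogenation erases it together with its geometry. In one operation the key step turns an open-chain diene ester, non-8-en-1-yl heptacos-26-enoate, into the complete macrocycle with loss of ethylene. The diene ester comes from commercial non-8-en-1-ol and a C27 ω-alkenoic acid assembled by a copper-catalysed C11 + C16 Grignard coupling.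

Key step: step 3

Remark: the target is achiral. Ring atoms are numbered O1, C2 (C=O), C3 … C35 (OCH2). Compound 8 is expected as an E/Z mixture; the E isomer is drawn and both isomers converge in step 4.

Step 1
Reactants: 1 11-bromoundec-1-ene; 2 16-bromohexadecanoic acid
Product: 5 heptacos-26-enoic acid, via undec-10-en-1-ylmagnesium bromide 3 (not isolated), via chloromagnesium 16-bromohexadecanoate 4 (not isolated)
Conditions: 1 (1.5 equiv), Mg, THF, rt to 40 °C; separately 2, MeMgCl (1.0 equiv), THF, −20 °C; combine, Li2CuCl4 (3 mol%), −20 °C to rt; then 1 M HCl
Reagents that add atoms: magnesium, [Mg] (retained in 3 only); methylmagnesium chloride, C[Mg]Cl (its MgCl is retained in 4 only); no reagent atom remains in 5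
Why: Kochi-type copper-catalysed sp3–sp3 coupling of a primary alkyl Grignard reagent with a primary alkyl bromide, in which the acid is masked in the flask as its magnesium carboxylate (inert to the Grignard reagent at −20 °C) and the terminal alkene is untouched.

Step 2
Reactants: 5 heptacos-26-enoic acid; 6 non-8-en-1-ol
Product: 7 non-8-en-1-yl heptacos-26-enoate
Conditions: DCC (1.1 equiv), DMAP (10 mol%), CH2Cl2 (THF co-solvent if needed), 0 °C to rt
Reagents that add atoms: none
Why: Steglich esterification of an unhindered acid with a primary alcohol, under neutral conditions that leave both terminal alkenes in place.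

Step 3
Reactants: 7 non-8-en-1-yl heptacos-26-enoate
Product: 8 (E)-oxacyclopentatriacont-27-en-2-one
Conditions: Grubbs II (5 mol%), 1,4-benzoquinone (10 mol%), CH2Cl2 (about 1 mM, slow addition of 7), reflux, Ar sparge
Reagents that add atoms: none
Why: Ring-closing olefin metathesis by the Chauvin mechanism: the ruthenium alkylidene loads onto one terminal alkene of 7, [2+2] cycloaddition with the other gives a ruthenacyclobutane, and cycloreversion forms the C27=C28 double bond with loss of ethylene, whose removal drives the reaction. The closest known reaction type is the macrocyclic RCM of α,ω-diene esters to large-ring lactones. The 35-membered ring closes in an endo mode, both former alkene CH carbons becoming the ring atoms C27 and C28, and the unbranched chain builds up no ring strain. No stereocentre is created, and the E/Z geometry of the new alkene is left uncontrolled on purpose because step 4 erases it. The step needs ring closure to win over acyclic diene metathesis oligomerisation, which high dilution and the reversibility of metathesis (oligomers back-bite to the monomeric ring) should secure; it also needs positional fidelity, which 1,4-benzoquinone should secure by quenching Ru–H species that would migrate the terminal alkenes and give ring-contracted homologues. The only Lewis-basic site, the ester, lies 24 and 7 methylenes away from the two alkenes, so no unproductive chelate to ruthenium can form.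

Step 4
Reactants: 8 (E)-oxacyclopentatriacont-27-en-2-one
Product: 9 oxacyclopentatriacontan-2-one (tetratriacontan-34-olide)
Conditions: H2 (1 atm), 10% Pd/C, EtOAc/THF, rt (after filtration of crude 8 through silica to remove ruthenium)
Reagents that add atoms: none
Why: Heterogeneous catalytic hydrogenation saturates the disubstituted C27=C28 alkene of either geometry, while the lactone is inert and no stereocentre is involved.

Compound list
1 | 11-bromoundec-1-ene | C=CCCCCCCCCCBr | starting material
2 | 16-bromohexadecanoic acid | OC(=O)CCCCCCCCCCCCCCCBr | starting material
3 | undec-10-en-1-ylmagnesium bromide | C=CCCCCCCCCC[Mg]Br | intermediate (not isolated)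
4 | chloromagnesium 16-bromohexadecanoate | BrCCCCCCCCCCCCCCCC(=O)O[Mg]Cl | intermediate (not isolated)
5 | heptacos-26-enoic acid | OC(=O)CCCCCCCCCCCCCCCCCCCCCCCCC=C | intermediate
6 | non-8-en-1-ol | C=CCCCCCCCO | starting material
7 | non-8-en-1-yl heptacos-26-enoate | O=C(CCCCCCCCCCCCCCCCCCCCCCCCC=C)OCCCCCCCC=C | intermediate
8 | (E)-oxacyclopentatriacont-27-en-2-one (Z isomer expected alongside) | O=C1CCCCCCCCCCCCCCCCCCCCCCCC/C=C/CCCCCCCO1 | intermediate
9 | oxacyclopentatriacontan-2-one (tetratriacontan-34-olide) | O=C1CCCCCCCCCCCCCCCCCCCCCCCCCCCCCCCCCO1 | target

Total step count: 4
Longest linear sequence: 4 steps (1 or 2 → 5 → 7 → 8 → 9)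

Steps most likely to fail

Step 3. Intermolecular acyclic diene metathesis may outrun ring closure, and ruthenium-hydride-mediated migration of the terminal double bonds before closure would shorten the ring by one or more CH2 units. The fallback sets out from 7 and replaces metathesis by a reductive carbonyl coupling. Ozonolysis (O3, CH2Cl2, −78 °C; then PPh3) cuts both vinyl groups and should give 8-oxooctyl 26-oxohexacosanoate F1, whose two aldehyde carbons are the future ring atoms C27 and C28. Intramolecular McMurry coupling (TiCl3(DME)1.5, Zn–Cu, DME, reflux, syringe-pump addition) should then join them as the C27=C28 alkene. Aldehydes couple much faster than an ester reacts with low-valent titanium, and the carbonyl positions cannot migrate. The fallback comes back to the route at 8, which goes on to step 4.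

Step 1. Wurtz-type homocoupling of the Grignard reagent and slow coupling of the poorly soluble magnesium carboxylate may leave bromo acid that is hard to separate from the product acid. The fallback sets out from 2 and 6 and reverses the polarity of the coupling. Steglich esterification (DCC, DMAP, CH2Cl2) should give non-8-en-1-yl 16-bromohexadecanoate F2, a neutral and soluble bromo ester. Zinc insertion (Zn dust, I2 cat., DMA, 80 °C) should give the ester-tolerant [16-(non-8-en-1-yloxy)-16-oxohexadecyl]zinc bromide F3. Negishi alkyl–alkyl coupling of F3 with 1 (Pd2(dba)3, PCyp3, N-methylimidazole, THF/NMP, 80 °C) should deliver the diene ester directly. The fallback comes back to the route at 7 and so replaces steps 1 and 2.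

Step 2. A 1,3-acyl shift of the O-acylisourea to the unreactive N-acylurea may compete if the waxy acid reacts slowly from a partial suspension. The fallback sets out from 5 and 6 and activates the alcohol instead of the acid: Mitsunobu esterification (PPh3, DIAD, THF/toluene, 0 °C to rt), in which the carboxylate of 5 displaces the oxyphosphonium derivative of 6. It comes back to the route at 7 and makes no compound outside the list (F0).

Further compounds
F1 | step 3 | 8-oxooctyl 26-oxohexacosanoate | O=C(CCCCCCCCCCCCCCCCCCCCCCCCC=O)OCCCCCCCC=O
F2 | step 1 | non-8-en-1-yl 16-bromohexadecanoate | O=C(CCCCCCCCCCCCCCCBr)OCCCCCCCC=C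
F3 | step 1 | [16-(non-8-en-1-yloxy)-16-oxohexadecyl]zinc bromide | O=C(CCCCCCCCCCCCCCC[Zn]Br)OCCCCCCCC=C
F0 | step 2 | none | none
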